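If I wanted L from X and Q in the flasks below, I had to ask first where each one must end.

the same everywhere: X 0.20 M
- delta: Q 0.10 M; G 0.12 M; temperature 40 °C; run made earlier
- spring: Q 0.100 M; G 0.0600 M; temperature 40 °C; time 20 min
- dawn: Q 0.100 M; G 0.0600 M; temperature −5 °C; time 20 min
- summer: Q 0.100 M; G 0.0600 M; temperature 25 °C; time 20 min
- winter: Q 0.100 M; G 0.0600 M; temperature 10 °C; time 20 min

delta run (percent of the X charged)

| time / min | L / % |
|---|---|
| 0.333 | 14.4 |
| 0.500 | 16.5 |
| 0.667 | 16.6 |
| 1.00 | 17.2 |
| 1.50 | 15.4 |
| 2.50 | 15.1 |
| 4.00 | 11.5 |

(scatter of a reading: 0.5 percentage points)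

- the flask with the highest amount of L, in percent of the X charged ("all alike" if they lie within 1.5 percentage points) (spring / dawn / summer / winter / all alike)
- final L, as a percentage of the X charged, in spring
- final L, as a percentage of the X charged, in dawn
- final L, as a percentage of the X charged, in summer
- final L, as a percentage of the X charged, in winter

- the earlier runs do not show what temperature does; that part of a forecast is a guess
- no earlier run changes the charge of G; that part of a forecast is a guess

I assumed that X and Q give L one to one, which makes Q the limiting reagent. My first extreme was a flask where nothing else happens and that step runs to the end. L then ends at the ceiling, 50.0% of the X charged, which is the charge of Q over the charge of X. Delta has the same ratio of charges, but its best reading was 17.2% at 1.00 min, so its fill, meaning L over the ceiling, read 34.4%. From there the readings sank to 11.5% at 4.00 min, which read as a fade of 0.134 min⁻¹, or a life of 7.45 min. My second extreme was a flask that stalls as delta did and keeps fading at that pace, which leaves 1.35% after 20 min.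

I expected the real flasks to lie between these two. Delta's readings had nearly stopped rising by 0.500 min, so at delta's pace the time allowed is 40.0 rise times but 2.68 fade lives. Cooling should slow both, by an amount that I could only guess. I reckoned that a cold flask might therefore rise slowly yet still in time, while its fade slowed too. So I bet on dawn, at −5 °C, with L between delta's 17.2% and the ceiling.

The forecast, unlike my bet, named winter, with 5% in spring, 17% in dawn, 14% in summer and 18% in winter: “Winter is narrowly best”.

Dawn came out highest at 24.8%, ahead of winter at 20.3%, summer at 12.5% and spring at 10.3%.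

    X + Q ⇌ L (K = 12.8 L mol⁻¹, k = 3.54 L mol⁻¹ min⁻¹, Ea = 49.0 kJ mol⁻¹, ΔH = −13.0 kJ mol⁻¹)
    X + Q ⇌ Z (K = 26.0 L mol⁻¹, k = 2.13 L mol⁻¹ min⁻¹, Ea = 61.0 kJ mol⁻¹, ΔH = −18.0 kJ mol⁻¹)
    Q + G → E (k = 0.522 L mol⁻¹ min⁻¹, Ea = 54.0 kJ mol⁻¹)
    Q → J (k = 2.38 × 10⁻⁴ min⁻¹, Ea = 98.0 kJ mol⁻¹)
    (constants at 25 °C)

Dawn's fill, its L over the ceiling of 50.0%, was 49.7%, and spring's was 20.6%. In spring the backward run from L to X + Q had the largest single effect on the final L: without that step L ended at 46.2% instead of 10.3%. In dawn the same step cost 3.9 percentage points. A neighbour of dawn charged with 0.060 M of Q has a ceiling of 30.0%, and dawn's fill gives 14.9% there; the computed flask held 15.7%.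

(All runs come from a simulation from invented constants, noise included.)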